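**Strategy.** Germacrane numbering: C10 is the methyl-bearing ether carbon, C5 the other ether carbon, C3 carries OAc, C4 carries C15. Ring A (O–C10–C1–C2–C3–C4–C5) is read as a Baeyer–Villiger-expanded cyclohexanone whose carbonyl C5 is flanked by C10 and C4. One pot joins methyl 2-methylacetoacetate and acrolein: catalytic asymmetric Michael addition (C1–C10) and aldol ring closure (C3–C4). The cis-ketol is trapped as a bridged lactone, so C10 fixes C3, and acrolein's carbonyl carbon becomes the oxygenated C3. Every later centre follows by substrate control. Ring B is closed last across the trans-disposed arms, which gives the in,out oxabicycle.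

Key step: step 1

Remark: the target's descriptors (3S,4S,5R,6S,7R,8R,10R; C6 = lactone-oxygen carbon, C7 bears C11, C8 = acyloxy carbon, C11–C13 = methylene-lactone carbons) describe the in,out isomer of the 11-oxabicyclo[4.4.1]undecane core (H-5 inside), and the route is built for exactly this isomer.

Step 1
Reactants: 1 methyl 2-methyl-3-oxobutanoate (racemic); 2 acrolein
Product: 5 (1R,4S)-4-methyl-2-oxabicyclo[2.2.2]octane-3,5-dione, via Michael adduct 3 (not isolated), via cis-ketol 4 (not isolated)
Conditions: 9-O-(9-phenanthryl)cupreine or 9-O-(9-phenanthryl)cupreidine (10 mol %, the pseudoenantiomer that gives (S)-3), CH2Cl2, −24 °C; then L-proline (20 mol %), DMF, 23 °C; then PPTS (20 mol %), 4 Å MS, PhMe, 50 °C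
Reagents that add atoms: none
Why: The bifunctional alkaloid (quinuclidine base, phenol hydrogen-bond donor; cupreine or its cupreidine pseudoenantiomer chosen so that (S)-3 results) adds the prochiral C10 enolate to the acrolein β-carbon (C1–C10), so C10 is set by the catalyst; proline then forms the enamine of the only enolisable ketone terminus (acetyl CH3 = C4), which closes onto the pendant aldehyde (C3–C4) in a 6-(enolendo)-exo-trig aldol. The closest known chemistry is the amine-catalysed Michael addition of α-substituted β-keto esters to enals followed by Robinson-type aldolisation, here held at the ketol stage. The aldol is reversible, and only the ketol whose C3 hydroxyl is cis to the C10 ester can close the second ring, the 2-oxabicyclo[2.2.2]octane lactone, by 6-exo-trig acyl transfer with loss of methanol, so C3 is relayed from C10 through the bridge. The step needs conjugate instead of 1,2-addition (soft, stabilised enolate), aldolisation without dehydration (proline at room temperature, only a weak acid in the last stage) and lactonisation of one ketol epimer only (bridge geometry).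

Step 2
Reactants: 5
Product: 6 (1R,4S)-4-methyl-5-(triethylsilyloxy)-2-oxabicyclo[2.2.2]oct-5-en-3-one
Conditions: Et3SiOTf, Et3N, CH2Cl2, −78 °C
Reagents that add atoms: triethylsilyl triflate, CC[Si](CC)(CC)OS(=O)(=O)C(F)(F)F
Why: Soft enolisation is possible only toward C4 and masks the ketone as its silyl enol ether (silyl enol ether formation), the low temperature keeping silylation ahead of β-elimination of the bridging carboxylate.

Step 3
Reactants: 6
Product: 7 (1R,4S)-4-methyl-5-(triethylsilyloxy)-2-oxabicyclo[2.2.2]oct-5-en-3-ol (lactol, both epimers at the hemiacetal carbon C9)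
Conditions: (i-Bu)2AlH (1.1 equiv), PhMe, −78 °C; aq. potassium sodium tartrate
Reagents that add atoms: none
Why: Partial hydride reduction of the only remaining carbonyl, the lactone, should stop at the bridged lactol (lactone-to-lactol reduction), which resists over-reduction.

Step 4
Reactants: 7
Product: 9 (2R,5R)-5-hydroxy-2-methyl-2-vinylcyclohexan-1-one, via silyl enol ether 8 (not isolated)
Conditions: Ph3PCH3Br, KN(SiMe3)2, THF, 0 °C → rt; then 1 M HCl, THF, 0 °C
Reagents that add atoms: methyltriphenylphosphonium bromide, C[P+](c1ccccc1)(c1ccccc1)c1ccccc1.[Br-]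
Why: Wittig methylenation of the lactol's open hydroxy-aldehyde form turns C9 into the vinyl CH (C9=C8) and frees the C3 hydroxyl cis to it, and dilute acid then hydrolyses the silyl enol ether back to the C5 ketone.

Step 5
Reactants: 9
Product: 10 (4R,7R)-4-hydroxy-7-methyl-7-vinyloxepan-2-one
Conditions: (Me3SiO)2, Me3SiOTf (10 mol %), CH2Cl2, −40 °C; then aq. NaHCO3
Reagents that add atoms: bis(trimethylsilyl) peroxide, C[Si](C)(C)OO[Si](C)(C)C
Why: Baeyer–Villiger oxidation: the quaternary, allylic C10 should migrate in preference to the C4 methylene and with retention, which inserts the ring-A oxygen between C5 and C10, while the silyl peroxide oxidises ketones without epoxidising the vinyl group.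

Step 6
Reactants: 10
Product: 11 (3S,4R,7R)-4-hydroxy-3-(hydroxymethyl)-7-methyl-7-vinyloxepan-2-one
Conditions: LiN(i-Pr)2 (2.3 equiv), THF, −78 → −40 °C; CH2O (gas), −78 °C
Reagents that add atoms: formaldehyde, C=O
Why: Fráter–Seebach-type hydroxymethylation of the alkoxide–enolate dianion: the electrophile should add to C4 anti to the C3 alkoxide, so C15 enters trans to O3 and cis to the C10 methyl.

Step 7
Reactants: 11
Product: 12 (3S,4R,7R)-4-hydroxy-7-methyl-3-[(triisopropylsilyloxy)methyl]-7-vinyloxepan-2-one
Conditions: i-Pr3SiCl, imidazole, DMF, 0 °C → rt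
Reagents that add atoms: triisopropylsilyl chloride, CC(C)[Si](Cl)(C(C)C)C(C)C
Why: The primary hydroxyl should be silylated selectively over the hindered secondary C3 hydroxyl (silyl ether formation), which stays free for its later inversion.

Step 8
Reactants: 12
Product: 13 2-(1,3-dithian-2-yl)-7-methyl-3-[(triisopropylsilyloxy)methyl]-7-vinyloxepane-2,4-diol (hemiketal, both C5 anomers; other centres as in 12)
Conditions: 1,3-dithiane, n-BuLi (3 equiv), THF, −30 °C; then 12, −78 → −40 °C
Reagents that add atoms: 1,3-dithiane, C1CSCSC1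
Why: The dithiane anion adds once to the lactone carbonyl C5 (masked formyl-anion addition) and the adduct is held as the hemiketal, which brings in C6 at the aldehyde oxidation level.

Step 9
Reactants: 13
Product: 14 2-(1,3-dithian-2-yl)-7-methyl-3-[(triisopropylsilyloxy)methyl]-7-vinyloxepan-4-ol (dithianyl, CH2OSi and 7-methyl on one face; 4-OH and vinyl on the other)
Conditions: Et3SiH, BF3·OEt2, CH2Cl2, −78 → −50 °C
Reagents that add atoms: none
Why: The Lewis acid ionises the hemiketal to the seven-membered oxocarbenium ion and the silane should deliver hydride to C5 anti to the neighbouring C4 substituent (reductive C-glycosidation type), so H-5 is trans to C15 and cis to the vinyl arm, the trans relation of the two future ring-B arms.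

Step 10
Reactants: 14
Product: 15 the C3-inverted acetate, 2-(1,3-dithian-2-yl)-7-methyl-3-[(triisopropylsilyloxy)methyl]-7-vinyloxepan-4-yl acetate (acetate, CH2OSi, dithianyl and 7-methyl all cis)
Conditions: AcOH, PPh3, DIAD, PhMe, 0 °C → rt
Reagents that add atoms: acetic acid, CC(=O)O
Why: Mitsunobu reaction: SN2 displacement of the activated C3 oxygen by acetate inverts C3 and places the acetate cis to C15, C6 and the C10 methyl, as in the target.

Step 11
Reactants: 15
Product: 16 2-formyl-7-methyl-3-[(triisopropylsilyloxy)methyl]-7-vinyloxepan-4-yl acetate (configuration as in 15)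
Conditions: MeI, CaCO3, MeCN/H2O (9:1), 45 °C
Reagents that add atoms: water, O
Why: S-Methylation turns the dithiane into a leaving group and water delivers the C6 aldehyde (dithioacetal hydrolysis) under buffered conditions that should leave the α-alkoxy centre C5, the acetate and the silyl ether intact.

Step 12
Reactants: 16
Product: 17 methyl 4-[4-acetoxy-7-methyl-3-[(triisopropylsilyloxy)methyl]-7-vinyloxepan-2-yl]-4-(triethylsilyloxy)but-2-ynoate (O5/O6 anti)
Conditions: methyl propiolate, LiN(SiMe3)2, THF, −78 °C; then 16; then Et3SiOTf, −78 °C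
Reagents that add atoms: methyl propiolate, C#CC(=O)OC; triethylsilyl triflate, CC[Si](CC)(CC)OS(=O)(=O)C(F)(F)F
Why: Addition of the lithium acetylide to the α-alkoxy aldehyde under Felkin–Anh (polar) control should give the 5,6-anti carbinol, the C6 configuration of the target, and the alkoxide is silylated in the same flask.

Step 13
Reactants: 17
Product: 18 the corresponding methyl (Z)-4-(triethylsilyloxy)but-2-enoate
Conditions: H2 (1 atm), Pd/CaCO3 poisoned with Pb(OAc)2, quinoline, EtOAc, rt
Reagents that add atoms: none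
Why: Syn semihydrogenation of the ynoate (Lindlar reduction) gives the (Z)-enoate; the silyl ether on O6 prevents butenolide formation and the hindered vinyl group on C10 should react far more slowly.

Step 14
Reactants: 18
Product: 19 the aldehyde in which the C10 vinyl group has become CH2CHO (C9H2–C8HO)
Conditions: PdCl2(PhCN)2 (10 mol %), CuCl2·2H2O (10 mol %), AgNO2 (5 mol %), O2 (1 atm), t-BuOH/MeNO2, rt
Reagents that add atoms: dioxygen, O=O
Why: Aldehyde-selective (anti-Markovnikov) Wacker oxidation: the quaternary, oxygen-bearing C10 next to the vinyl group disfavours attack at C9, so C8 becomes the aldehyde, and the electron-poor (Z)-enoate is not touched.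

Step 15
Reactants: 19
Product: 21 ring-B-closed hydroxy α-methylene ester (in,out-11-oxabicyclo[4.4.1]undecane; C8–OH trans to the C7 acrylate arm; 6-OSiEt3, 15-OSi(i-Pr)3, 3-OAc), via Mannich base 20 (not isolated)
Conditions: SmI2 (2.5 equiv), HMPA, THF, −78 °C; Me2N=CH2 I, −78 → 0 °C; then MeI, rt; aq. NaHCO3
Reagents that add atoms: N,N-dimethylmethyleneiminium iodide, C=[N+](C)C.[I-]
Why: SmI2 reduces the C8 aldehyde to a ketyl that adds 7-exo-trig to C7 of the (Z)-enoate from the face of the C5 tether (A(1,3) strain keeps H-6 in the enoate plane, so H-6 and H-7 should end up anti and the C8 oxygen anti to the C11 arm), the trivalent samarium enolate is trapped by the iminium salt (Mannich reaction) and quaternisation–elimination leaves the α-methylene ester; because C5 and C10 were fixed trans beforehand, the ring that closes can only be the in,out bicycle (ketyl–olefin cyclisation).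

Step 16
Reactants: 22 (E)-but-2-enal (crotonaldehyde)
Product: 23 (Z)-2-iodobut-2-enal
Conditions: I2, K2CO3, DMAP (20 mol %), THF/H2O (1:1), rt
Reagents that add atoms: iodine, II
Why: Amine-catalysed α-iodination of the enal (conjugate addition, iodination, elimination) should give the thermodynamic (Z)-α-iodoenal with CHO trans to the methyl group.

Step 17
Reactants: 23
Product: 24 (Z)-2-iodobut-2-en-1-ol
Conditions: NaBH4, CeCl3·7H2O, MeOH, 0 °C
Reagents that add atoms: none
Why: Luche 1,2-reduction of the enal leaves the vinyl iodide and its geometry untouched.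

Step 18
Reactants: 24
Product: 25 (Z)-tert-butyl[(2-iodobut-2-en-1-yl)oxy]dimethylsilane
Conditions: t-BuMe2SiCl, imidazole, CH2Cl2, 0 °C → rt
Reagents that add atoms: tert-butyldimethylsilyl chloride, CC(C)(C)[Si](C)(C)Cl
Why: Silyl ether formation protects the primary hydroxyl with the group that is removed in the final step.

Step 19
Reactants: 25
Product: 26 (Z)-2-[(tert-butyldimethylsilyloxy)methyl]but-2-enoic acid
Conditions: t-BuLi (2.1 equiv), Et2O, −78 °C; CO2; 1 M HCl
Reagents that add atoms: carbon dioxide, O=C=O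
Why: Iodine–lithium exchange and carboxylation proceed with retention of alkene geometry, so the carboxyl group ends cis to the methyl group as in the target's acyl residue.

Step 20
Reactants: 21; 26
Product: 27 the C8 ester of 21 with 26, C8 inverted (acyloxy group cis to the C7 acrylate arm)
Conditions: PPh3, DIAD, PhMe, 0 °C → rt
Reagents that add atoms: none
Why: Mitsunobu esterification inverts C8, converting the alcohol expected from step 15 into the ester with the target's C8 configuration.

Step 21
Reactants: 27
Product: 29 the target, CNP0195618.1, via triol ester 28 (not isolated)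
Conditions: HF·pyridine, pyridine, THF, 0 °C → rt; then PPTS, CH2Cl2, rt
Reagents that add atoms: none
Why: Fluoride-mediated removal of the three silyl ethers frees O6, which should lactonise onto the acrylate ester to give the trans-fused α-methylene-γ-butyrolactone, while the acetate and the C8 ester survive these mildly acidic conditions.

**Compound list**

1 | methyl 2-methyl-3-oxobutanoate (racemic) | CC(=O)C(C)C(=O)OC | starting material
2 | acrolein | C=CC=O | starting material
3 | methyl (S)-2-acetyl-2-methyl-5-oxopentanoate | CC(=O)[C@](C)(CCC=O)C(=O)OC | intermediate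
4 | methyl (1S,4R)-4-hydroxy-1-methyl-2-oxocyclohexane-1-carboxylate (OH cis to CO2Me) | O=C1C[C@H](O)CC[C@]1(C)C(=O)OC | intermediate
5 | (1R,4S)-4-methyl-2-oxabicyclo[2.2.2]octane-3,5-dione | O=C1C[C@H]2CC[C@]1(C)C(=O)O2 | intermediate
6 | (1R,4S)-4-methyl-5-(triethylsilyloxy)-2-oxabicyclo[2.2.2]oct-5-en-3-one | CC[Si](CC)(CC)OC1=C[C@H]2CC[C@]1(C)C(=O)O2 | intermediate
7 | (1R,4S)-4-methyl-5-(triethylsilyloxy)-2-oxabicyclo[2.2.2]oct-5-en-3-ol (lactol epimers) | CC[Si](CC)(CC)OC1=C[C@H]2CC[C@]1(C)C(O)O2 | intermediate
8 | 4-methyl-3-(triethylsilyloxy)-4-vinylcyclohex-2-en-1-ol (OH cis to vinyl) | CC[Si](CC)(CC)OC1=C[C@H](O)CC[C@]1(C)C=C | intermediate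
9 | (2R,5R)-5-hydroxy-2-methyl-2-vinylcyclohexan-1-one | O=C1C[C@H](O)CC[C@]1(C)C=C | intermediate
10 | (4R,7R)-4-hydroxy-7-methyl-7-vinyloxepan-2-one | C=C[C@@]1(C)CC[C@@H](O)CC(=O)O1 | intermediate
11 | (3S,4R,7R)-4-hydroxy-3-(hydroxymethyl)-7-methyl-7-vinyloxepan-2-one | C=C[C@@]1(C)CC[C@@H](O)[C@H](CO)C(=O)O1 | intermediate
12 | (3S,4R,7R)-4-hydroxy-7-methyl-3-[(triisopropylsilyloxy)methyl]-7-vinyloxepan-2-one | C=C[C@@]1(C)CC[C@@H](O)[C@H](CO[Si](C(C)C)(C(C)C)C(C)C)C(=O)O1 | intermediate
13 | 2-(1,3-dithian-2-yl)-7-methyl-3-[(triisopropylsilyloxy)methyl]-7-vinyloxepane-2,4-diol (hemiketal anomers) | C=C[C@@]1(C)CC[C@@H](O)[C@H](CO[Si](C(C)C)(C(C)C)C(C)C)C(O)(C2SCCCS2)O1 | intermediate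
14 | 2-(1,3-dithian-2-yl)-7-methyl-3-[(triisopropylsilyloxy)methyl]-7-vinyloxepan-4-ol (H-5 cis to vinyl; OH trans to CH2OSi) | C=C[C@@]1(C)CC[C@@H](O)[C@H](CO[Si](C(C)C)(C(C)C)C(C)C)[C@H](C2SCCCS2)O1 | intermediate
15 | 2-(1,3-dithian-2-yl)-7-methyl-3-[(triisopropylsilyloxy)methyl]-7-vinyloxepan-4-yl acetate (C3 inverted, all-cis with 7-methyl) | C=C[C@@]1(C)CC[C@H](OC(C)=O)[C@H](CO[Si](C(C)C)(C(C)C)C(C)C)[C@H](C2SCCCS2)O1 | intermediate
16 | 2-formyl-7-methyl-3-[(triisopropylsilyloxy)methyl]-7-vinyloxepan-4-yl acetate | C=C[C@@]1(C)CC[C@H](OC(C)=O)[C@H](CO[Si](C(C)C)(C(C)C)C(C)C)[C@H](C=O)O1 | intermediate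
17 | methyl 4-[4-acetoxy-7-methyl-3-[(triisopropylsilyloxy)methyl]-7-vinyloxepan-2-yl]-4-(triethylsilyloxy)but-2-ynoate (5,6-anti) | C=C[C@@]1(C)CC[C@H](OC(C)=O)[C@H](CO[Si](C(C)C)(C(C)C)C(C)C)[C@H]([C@@H](O[Si](CC)(CC)CC)C#CC(=O)OC)O1 | intermediate
18 | methyl (Z)-4-[4-acetoxy-7-methyl-3-[(triisopropylsilyloxy)methyl]-7-vinyloxepan-2-yl]-4-(triethylsilyloxy)but-2-enoate | C=C[C@@]1(C)CC[C@H](OC(C)=O)[C@H](CO[Si](C(C)C)(C(C)C)C(C)C)[C@H]([C@@H](O[Si](CC)(CC)CC)/C=C\C(=O)OC)O1 | intermediate
19 | methyl (Z)-4-[4-acetoxy-7-methyl-7-(2-oxoethyl)-3-[(triisopropylsilyloxy)methyl]oxepan-2-yl]-4-(triethylsilyloxy)but-2-enoate | O=CC[C@@]1(C)CC[C@H](OC(C)=O)[C@H](CO[Si](C(C)C)(C(C)C)C(C)C)[C@H]([C@@H](O[Si](CC)(CC)CC)/C=C\C(=O)OC)O1 | intermediate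
20 | ring-B-closed Mannich base: methyl 3-(dimethylamino)-2-(bicyclic C7 substituent)propanoate, C8–OH trans to the C7 arm | COC(=O)C(CN(C)C)[C@H]1[C@H](O[Si](CC)(CC)CC)[C@@H]2O[C@](C)(CC[C@H](OC(C)=O)[C@@H]2CO[Si](C(C)C)(C(C)C)C(C)C)C[C@@H]1O | intermediate
21 | ring-B-closed hydroxy α-methylene ester (in,out-11-oxabicyclo[4.4.1]undecane; C8–OH trans to the C7 acrylate arm) | C=C(C(=O)OC)[C@H]1[C@H](O[Si](CC)(CC)CC)[C@@H]2O[C@](C)(CC[C@H](OC(C)=O)[C@@H]2CO[Si](C(C)C)(C(C)C)C(C)C)C[C@@H]1O | intermediate
22 | (E)-but-2-enal | C/C=C/C=O | starting material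
23 | (Z)-2-iodobut-2-enal | C/C=C(\I)C=O | intermediate
24 | (Z)-2-iodobut-2-en-1-ol | C/C=C(\I)CO | intermediate
25 | (Z)-tert-butyl[(2-iodobut-2-en-1-yl)oxy]dimethylsilane | C/C=C(\I)CO[Si](C)(C)C(C)(C)C | intermediate
26 | (Z)-2-[(tert-butyldimethylsilyloxy)methyl]but-2-enoic acid | C/C=C(\C(=O)O)CO[Si](C)(C)C(C)(C)C | intermediate
27 | fully protected seco-lactone: C8 ester of 21 with 26 (C8 inverted) | C=C(C(=O)OC)[C@H]1[C@H](O[Si](CC)(CC)CC)[C@@H]2O[C@](C)(CC[C@H](OC(C)=O)[C@@H]2CO[Si](C(C)C)(C(C)C)C(C)C)C[C@H]1OC(=O)/C(=C\C)CO[Si](C)(C)C(C)(C)C | intermediate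
28 | desilylated triol methyl ester (6-OH, 15-OH and side-chain OH free) | C=C(C(=O)OC)[C@H]1[C@H](O)[C@@H]2O[C@](C)(CC[C@H](OC(C)=O)[C@@H]2CO)C[C@H]1OC(=O)/C(=C\C)CO | intermediate
29 | CNP0195618.1 | C=C1C(=O)O[C@@H]2[C@@H]3O[C@](C)(CC[C@H](OC(C)=O)[C@@H]3CO)C[C@@H](OC(=O)/C(=C\C)CO)[C@@H]12 | target

**Totals.** 21 steps in all; longest linear sequence 17 steps (steps 1–15, 20, 21).

**Steps most likely to fail**

1. Step 15 (closure of ring B). The strained trans-bridged seven-membered ring may close too slowly, so that the ketyl is simply reduced or dimerises, and trapping of the enolate may be incomplete.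

2. Step 20 (Mitsunobu esterification at C8). Displacement at the hindered ring carbinol may be outrun by elimination toward C9 or may not proceed, and the C8 configuration formed in step 15 may differ from the one assumed. The fallback inverts by oxidation and reduction and then acylates with retention. From 21, Dess–Martin oxidation would give the C8 ketone F1. Reduction from the more open face (NaBH4, CeCl3·7H2O, −78 °C) would give the epimeric alcohol F2. Yamaguchi esterification with 26 (2,4,6-trichlorobenzoyl chloride, Et3N, DMAP) returns to the route at 27.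

3. Step 1 (key step). Dehydration of the ketol to the conjugated enone may outrun lactonisation, so that material leaves the sequence before the bridge forms. The fallback builds the lactone by conjugate addition instead of acyl transfer and sets out from 1 and 2. The same Michael addition followed by deliberate aldol condensation (TsOH, PhH, reflux) would give methyl (S)-1-methyl-2-oxocyclohex-3-ene-1-carboxylate F3. Cold LiOH hydrolysis would give (S)-1-methyl-2-oxocyclohex-3-ene-1-carboxylic acid F4. Acid-catalysed intramolecular oxa-Michael addition of the carboxyl group to C3, possible only on the face of C9, returns to the route at 5.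

Further compounds
F1 | step 20 | C8 ketone derived from 21 | C=C(C(=O)OC)[C@H]1[C@H](O[Si](CC)(CC)CC)[C@@H]2O[C@](C)(CC[C@H](OC(C)=O)[C@@H]2CO[Si](C(C)C)(C(C)C)C(C)C)CC1=O
F2 | step 20 | C8 epimer of 21 (C8–OH cis to the C7 acrylate arm) | C=C(C(=O)OC)[C@H]1[C@H](O[Si](CC)(CC)CC)[C@@H]2O[C@](C)(CC[C@H](OC(C)=O)[C@@H]2CO[Si](C(C)C)(C(C)C)C(C)C)C[C@H]1O
F3 | step 1 | methyl (S)-1-methyl-2-oxocyclohex-3-ene-1-carboxylate | O=C1C=CCC[C@]1(C)C(=O)OC
F4 | step 1 | (S)-1-methyl-2-oxocyclohex-3-ene-1-carboxylic acid | O=C1C=CCC[C@]1(C)C(=O)O
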